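**Retrosynthetic overview**
1. Last bond: C(sp3)–C(sp2) B-alkyl Suzuki–Miyaura union of a hydroborated 6-vinyl-1,2-dioxane acid with a (Z)-iodomethylidene octalin, instead of an olefination of an octalone.
2. Octalin: ring B is bought (2,2-dimethylcyclohexanone); ring A is closed by a copper-catalysed borylative cyclisation of a terminal alkyne onto an allylic phosphate, whose syn-borylcupration fixes the exocyclic (Z) geometry.
3. 1,2-Dioxane: H2O2 acts as a twofold nucleophile, first opening an (S,S)-epoxide at its tertiary carbon (sets C6), then closing the ring by SN2 on a secondary mesylate (sets C3); no hydroperoxide conjugate addition.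
4. C2 and C3 come from an Evans syn-aldol, C6 from a Shi epoxidation; the carbinol left by the epoxide opening is dehydrated to the vinyl handle.
5. Ring order: ring B (purchased), then the dioxane ring and ring A in parallel, then the coupling.

Assumption: (4-iodobut-1-yn-1-yl)trimethylsilane (24) and the L-fructose-derived enantiomer of the Shi ketone are taken as purchasable; C2, C3 and C6 in the text follow the target name.

**Dioxane branch**

Step 1
Reactants: 1 3-methylbut-3-en-2-ol (racemic); 2 triethyl orthoacetate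
Product: 4 ethyl (4E)-4-methylhex-4-enoate, via ketene acetal 3 (not isolated)
Conditions: EtCO2H (5 mol%), neat, 140 °C, EtOH distilled off
Reagents that add atoms: none
Why: Johnson–Claisen rearrangement, whose chair transition state with the carbinol methyl equatorial gives the (E)-trisubstituted alkene (≥95:5) and erases the racemic carbinol centre.

Step 2
Reactants: 4 ethyl (4E)-4-methylhex-4-enoate
Product: 5 (4E)-4-methylhex-4-enal
Conditions: i-Bu2AlH (1.05 equiv), CH2Cl2, −78 °C; aq. KNaC4H4O6 work-up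
Reagents that add atoms: none
Why: Partial hydride reduction of an ester stops at the aldehyde level at −78 °C and leaves the isolated alkene untouched.

Step 3
Reactants: 5 (4E)-4-methylhex-4-enal; 6 (4S)-4-benzyl-3-propanoyl-1,3-oxazolidin-2-one
Product: 8 (4S)-4-benzyl-3-[(2S,3R,6E)-3-hydroxy-2,6-dimethyloct-6-enoyl]-1,3-oxazolidin-2-one, via boron enolate 7 (not isolated)
Conditions: 6, Bu2BOTf (1.1 equiv), i-Pr2NEt (1.2 equiv), CH2Cl2, 0 °C; then 5, −78 → 0 °C; pH 7 buffer, MeOH, 30% H2O2
Reagents that add atoms: none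
Why: Evans syn-aldol reaction in which the (Z)-boron enolate reacts through a Zimmerman–Traxler chair on the face away from the benzyl group, setting C2 as (S) and the carbinol carbon as (R) (dr typically >95:5), the carbinol being set opposite to the target on purpose because it is inverted in step 9.

Step 4
Reactants: 8 aldol adduct
Product: 9 (2R,3R,6E)-2,6-dimethyloct-6-ene-1,3-diol
Conditions: LiBH4 (2 equiv), MeOH (2 equiv), THF, 0 °C
Reagents that add atoms: none
Why: Reductive cleavage of the N-acyl oxazolidinone at the exocyclic carbonyl gives the 1,3-diol without touching either stereocentre (the C2 descriptor changes only through the priority rules) and returns the auxiliary.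

Step 5
Reactants: 9 diol
Product: 10 (2R,3R,6E)-1-[(tert-butyldiphenylsilyl)oxy]-2,6-dimethyloct-6-en-3-ol
Conditions: TBDPSCl (1.05 equiv), imidazole, CH2Cl2, 0 °C
Reagents that add atoms: tert-butyl(chloro)diphenylsilane, CC(C)(C)[Si](Cl)(c1ccccc1)c1ccccc1
Why: Sterically selective silylation of the primary hydroxyl keeps the future carboxyl carbon in a form without an acidic α-hydrogen, so the later sulfonate displacement cannot become an E1cB elimination.

Step 6
Reactants: 10 silyl ether alcohol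
Product: 11 (2R,3R,6E)-1-[(tert-butyldiphenylsilyl)oxy]-2,6-dimethyloct-6-en-3-yl methanesulfonate
Conditions: MsCl (1.3 equiv), Et3N, CH2Cl2, 0 °C
Reagents that add atoms: methanesulfonyl chloride, CS(=O)(=O)Cl
Why: O-Sulfonylation of the secondary alcohol (retention, the C–O bond is not broken) installs the leaving group for the stereoinvertive ring closure.

Step 7
Reactants: 11 mesylate
Product: 12 (2R,3R)-1-[(tert-butyldiphenylsilyl)oxy]-5-[(2S,3S)-2,3-dimethyloxiran-2-yl]-2-methylpentan-3-yl methanesulfonate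
Conditions: L-fructose-derived Shi ketone (30 mol%), KHSO5 (Oxone, 1.5 equiv), K2CO3, Bu4NHSO4, MeCN/CH2(OMe)2/aq. Na2B4O7 buffer (pH 10.5), 0 °C
Reagents that add atoms: potassium peroxymonosulfate (Oxone), [K+].[O-]S(=O)(=O)OO
Why: Shi asymmetric epoxidation, in which the chiral dioxirane transfers oxygen through a spiro transition state and the enantiomer of the usual ketone gives the (2S,3S)-oxirane of the (E)-trisubstituted alkene under reagent control, so that one later inversion delivers C6 of the target.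

Step 8
Reactants: 12 epoxy mesylate
Product: 13 (2R,3R,6R,7S)-1-[(tert-butyldiphenylsilyl)oxy]-6-hydroperoxy-7-hydroxy-2,6-dimethyloctan-3-yl methanesulfonate
Conditions: anhydrous H2O2 in Et2O (10 equiv, dried over MgSO4), H3PMo12O40 (3 mol%), Et2O, 20 °C
Reagents that add atoms: hydrogen peroxide, OO
Why: Acid-catalysed perhydrolysis of an epoxide, in which H2O2 opens the activated oxirane at the tertiary carbon from the rear face (Markovnikov regiochemistry, inversion) and so fixes the quaternary peroxy carbon with the spatial arrangement of C6 in the target while the secondary carbinol is untouched.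

Step 9
Reactants: 13 hydroxy hydroperoxide
Product: 14 (1S)-1-[(3R,6S)-6-{(2R)-1-[(tert-butyldiphenylsilyl)oxy]propan-2-yl}-3-methyl-1,2-dioxan-3-yl]ethan-1-ol
Conditions: CsOH·H2O (1.2 equiv), DMF, 0 → 20 °C
Reagents that add atoms: none
Why: Intramolecular peroxide alkylation (6-exo-tet SN2) in which only the hydroperoxide (pKa about 12.5) is deprotonated and its α-effect oxygen displaces the secondary mesylate with inversion, turning the (R) carbinol carbon into the (S)-configured C3 of the dioxane.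

Step 10
Reactants: 14 hydroxyethyl dioxane
Product: 16 tert-butyl{(2R)-2-[(3S,6R)-6-ethenyl-6-methyl-1,2-dioxan-3-yl]propoxy}diphenylsilane, via sulfamate ester 15 (not isolated)
Conditions: Burgess reagent (MeO2CN−SO2N+Et3, 2.5 equiv), PhMe, 20 → 70 °C
Reagents that add atoms: none
Why: Burgess dehydration, whose syn-elimination can only take a hydrogen from the methyl group because the other neighbour is the quaternary peroxy carbon, so the terminal vinyl group forms and the superfluous carbinol stereocentre disappears.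

Step 11
Reactants: 16 vinyl dioxane silyl ether
Product: 17 (2R)-2-[(3S,6R)-6-ethenyl-6-methyl-1,2-dioxan-3-yl]propan-1-ol
Conditions: Bu4NF (1.5 equiv), AcOH (1.5 equiv), THF, 0 → 20 °C
Reagents that add atoms: none
Why: Fluoride-driven silyl ether cleavage, buffered with acetic acid so that the medium stays non-basic and the dialkyl peroxide is not opened by Kornblum–DeLaMare-type deprotonation.

Step 12
Reactants: 17 vinyl dioxane alcohol
Product: 19 (2S)-2-[(3S,6R)-6-ethenyl-6-methyl-1,2-dioxan-3-yl]propanoic acid, via aldehyde 18 (not isolated)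
Conditions: TEMPO (20 mol%), PhI(OAc)2 (2.5 equiv), MeCN/H2O 1:1, 20 °C
Reagents that add atoms: water, O
Why: Oxoammonium (TEMPO/PhI(OAc)2) oxidation of the primary alcohol through the aldehyde to the acid under near-neutral conditions that neither cleave the O–O bond, epimerise C2 nor touch the monosubstituted alkene, and it is done here so that no oxidant is needed once the electron-rich diene is present.

**Octalin branch**

Step 13
Reactants: 20 2,2-dimethylcyclohexan-1-one; 21 dimethyl carbonate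
Product: 22 methyl 3,3-dimethyl-2-oxocyclohexane-1-carboxylate (racemic)
Conditions: NaH (2.2 equiv), THF, reflux; AcOH quench
Reagents that add atoms: none
Why: Claisen-type carbomethoxylation of the ketone enolate, which can only form on the CH2 side because the other α-carbon is quaternary, is driven by deprotonation of the β-keto ester, and its racemic centre is erased in step 14.

Step 14
Reactants: 22 β-keto ester
Product: 23 methyl 3,3-dimethyl-2-{[(trifluoromethyl)sulfonyl]oxy}cyclohex-1-ene-1-carboxylate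
Conditions: Tf2O (1.2 equiv), i-Pr2NEt (1.5 equiv), CH2Cl2, −78 → 0 °C
Reagents that add atoms: trifluoromethanesulfonic anhydride, O=S(=O)(OS(=O)(=O)C(F)(F)F)C(F)(F)F
Why: O-Sulfonylation of the β-keto ester enol gives the only possible enol triflate, an activated electrophile for cross-coupling.

Step 15
Reactants: 23 enol triflate; 24 (4-iodobut-1-yn-1-yl)trimethylsilane
Product: 26 methyl 3,3-dimethyl-2-[4-(trimethylsilyl)but-3-yn-1-yl]cyclohex-1-ene-1-carboxylate, via alkylzinc iodide 25 (not isolated)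
Conditions: 24, Zn dust (activated with BrCH2CH2Br and Me3SiCl), THF, 40 °C; then 23, PdCl2(dppf) (5 mol%), THF/NMP, 50 °C
Reagents that add atoms: none
Why: Negishi cross-coupling in which zinc inserts into the primary C–I bond and PdCl2(dppf) joins the alkylzinc to the electron-poor β-triflyloxy enoate, the wide-bite-angle ligand suppressing β-hydride elimination and the silyl cap protecting the alkyne.

Step 16
Reactants: 26 coupled ester
Product: 27 {3,3-dimethyl-2-[4-(trimethylsilyl)but-3-yn-1-yl]cyclohex-1-en-1-yl}methanol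
Conditions: i-Bu2AlH (2.5 equiv), CH2Cl2, −78 → 0 °C
Reagents that add atoms: none
Why: 1,2-Reduction of the conjugated ester to the allylic alcohol by an electrophilic hydride that reduces neither the tetrasubstituted alkene nor the silylalkyne.

Step 17
Reactants: 27 silylalkyne alcohol
Product: 28 [2-(but-3-yn-1-yl)-3,3-dimethylcyclohex-1-en-1-yl]methanol
Conditions: K2CO3 (0.2 equiv), MeOH, 20 °C
Reagents that add atoms: none
Why: Base-catalysed methanolysis of the C(sp)–Si bond frees the terminal alkyne needed for regioselective borylcupration.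

Step 18
Reactants: 28 alkynol
Product: 29 [2-(but-3-yn-1-yl)-3,3-dimethylcyclohex-1-en-1-yl]methyl diethyl phosphate
Conditions: ClP(O)(OEt)2 (1.2 equiv), pyridine, DMAP (5 mol%), CH2Cl2, 0 °C
Reagents that add atoms: diethyl chlorophosphate, CCOP(=O)(Cl)OCC
Why: O-Phosphorylation turns the primary allylic alcohol into a leaving group that organocopper species displace readily but that cannot react in the SN2′ sense because the γ-carbon is fully substituted.

Step 19
Reactants: 29 allylic phosphate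
Product: 31 2-{(Z)-[5,5-dimethyl-3,4,5,6,7,8-hexahydronaphthalen-2(1H)-ylidene]methyl}-4,4,5,5-tetramethyl-1,3,2-dioxaborolane, via β-borylalkenylcopper 30 (not isolated)
Conditions: CuCl (10 mol%), Xantphos (10 mol%), NaOtBu (1.3 equiv), B2pin2 (1.3 equiv), THF, 20 °C, 0.02 M, slow addition of 29
Reagents that add atoms: bis(pinacolato)diboron, CC1(C)OB(OC1(C)C)B1OC(C)(C)C(C)(C)O1
Why: Proposed new method: copper-catalysed borylative cyclisation in which the Cu–B bond of (Xantphos)Cu–Bpin adds syn across the terminal alkyne with boron on the terminal carbon and the internal C–Cu bond then alkylates the allylic phosphate carbon with retention at the sp2 carbon (ring A closes as a six-membered ring, the SN2′ alternative would be a four-membered ring), so boron must end up cis to C1, which is the (Z)-alkylidene; the closest known reaction type is the copper-catalysed syn-carboboration of terminal alkynes with B2pin2 and alkyl or allyl electrophiles, including borylative exo-cyclisations onto tethered electrophiles.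

Step 20
Reactants: 31 alkenylboronate
Product: 32 (2Z)-2-(iodomethylidene)-5,5-dimethyl-1,2,3,4,5,6,7,8-octahydronaphthalene
Conditions: NaOH (3 M aq., 3 equiv), I2 (1.2 equiv), THF, 0 °C, dark
Reagents that add atoms: iodine, II
Why: Iododeboronation of the hydroxide-activated alkenylboronate (ipso substitution) proceeds with retention, and the anionic boronate is far more nucleophilic than the tetrasubstituted ring alkene, so the (Z)-alkenyl iodide results.

**Union**

Step 21
Reactants: 19 vinyl dioxane acid; 32 (Z)-alkenyl iodide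
Product: 34 (2S)-2-[(3S,6S)-6-{3-[(2Z)-5,5-dimethyl-3,4,5,6,7,8-hexahydronaphthalen-2(1H)-ylidene]propyl}-6-methyl-1,2-dioxan-3-yl]propanoic acid (target), via B-alkyl-9-BBN 33 (not isolated)
Conditions: 19, 9-BBN-H (2.3 equiv), THF, 0 → 20 °C; then 32, PdCl2(dppf) (10 mol%), AsPh3 (10 mol%), Cs2CO3 (4 equiv), DMF/H2O, 20 °C, dark; citric acid work-up
Reagents that add atoms: none
Why: B-alkyl Suzuki–Miyaura coupling in which 9-BBN-H adds anti-Markovnikov to the vinyl group (the first equivalent is taken up by the acid as an acyloxyborane that the aqueous base hydrolyses again) and the alkylborane couples with the alkenyl iodide at room temperature with retention of the (Z) geometry, conditions that a dialkyl peroxide and a carboxylate are expected to survive and that touch no stereocentre.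

**Compound list**
1 | 3-methylbut-3-en-2-ol (racemic) | CC(O)C(C)=C | starting material
2 | triethyl orthoacetate | CC(OCC)(OCC)OCC | starting material
3 | 1-ethoxy-1-[(3-methylbut-3-en-2-yl)oxy]ethene | C=C(OCC)OC(C)C(C)=C | intermediate
4 | ethyl (4E)-4-methylhex-4-enoate | CCOC(=O)CC/C(C)=C/C | intermediate
5 | (4E)-4-methylhex-4-enal | O=CCC/C(C)=C/C | intermediate
6 | (4S)-4-benzyl-3-propanoyl-1,3-oxazolidin-2-one | CCC(=O)N1[C@@H](Cc2ccccc2)COC1=O | starting material
7 | (4S)-4-benzyl-3-{(1Z)-1-[(dibutylboranyl)oxy]prop-1-en-1-yl}-1,3-oxazolidin-2-one | C/C=C(\OB(CCCC)CCCC)N1[C@@H](Cc2ccccc2)COC1=O | intermediate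
8 | (4S)-4-benzyl-3-[(2S,3R,6E)-3-hydroxy-2,6-dimethyloct-6-enoyl]-1,3-oxazolidin-2-one | C[C@H](C(=O)N1[C@@H](Cc2ccccc2)COC1=O)[C@H](O)CC/C(C)=C/C | intermediate
9 | (2R,3R,6E)-2,6-dimethyloct-6-ene-1,3-diol | C[C@H](CO)[C@H](O)CC/C(C)=C/C | intermediate
10 | (2R,3R,6E)-1-[(tert-butyldiphenylsilyl)oxy]-2,6-dimethyloct-6-en-3-ol | C[C@H](CO[Si](c1ccccc1)(c2ccccc2)C(C)(C)C)[C@H](O)CC/C(C)=C/C | intermediate
11 | (2R,3R,6E)-1-[(tert-butyldiphenylsilyl)oxy]-2,6-dimethyloct-6-en-3-yl methanesulfonate | C[C@H](CO[Si](c1ccccc1)(c2ccccc2)C(C)(C)C)[C@H](OS(C)(=O)=O)CC/C(C)=C/C | intermediate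
12 | (2R,3R)-1-[(tert-butyldiphenylsilyl)oxy]-5-[(2S,3S)-2,3-dimethyloxiran-2-yl]-2-methylpentan-3-yl methanesulfonate | C[C@H](CO[Si](c2ccccc2)(c3ccccc3)C(C)(C)C)[C@H](OS(C)(=O)=O)CC[C@@]1(C)[C@H](C)O1 | intermediate
13 | (2R,3R,6R,7S)-1-[(tert-butyldiphenylsilyl)oxy]-6-hydroperoxy-7-hydroxy-2,6-dimethyloctan-3-yl methanesulfonate | C[C@H](CO[Si](c1ccccc1)(c2ccccc2)C(C)(C)C)[C@H](OS(C)(=O)=O)CC[C@@](C)(OO)[C@H](C)O | intermediate
14 | (1S)-1-[(3R,6S)-6-{(2R)-1-[(tert-butyldiphenylsilyl)oxy]propan-2-yl}-3-methyl-1,2-dioxan-3-yl]ethan-1-ol | C[C@H](CO[Si](c2ccccc2)(c3ccccc3)C(C)(C)C)[C@@H]1CC[C@](C)([C@H](C)O)OO1 | intermediate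
15 | triethylammonium salt of the N-(methoxycarbonyl)sulfamate ester of 14 | C[C@H](CO[Si](c2ccccc2)(c3ccccc3)C(C)(C)C)[C@@H]1CC[C@](C)([C@H](C)OS(=O)(=O)[N-]C(=O)OC)OO1.CC[NH+](CC)CC | intermediate
16 | tert-butyl{(2R)-2-[(3S,6R)-6-ethenyl-6-methyl-1,2-dioxan-3-yl]propoxy}diphenylsilane | C[C@H](CO[Si](c2ccccc2)(c3ccccc3)C(C)(C)C)[C@@H]1CC[C@](C)(C=C)OO1 | intermediate
17 | (2R)-2-[(3S,6R)-6-ethenyl-6-methyl-1,2-dioxan-3-yl]propan-1-ol | C[C@H](CO)[C@@H]1CC[C@](C)(C=C)OO1 | intermediate
18 | (2S)-2-[(3S,6R)-6-ethenyl-6-methyl-1,2-dioxan-3-yl]propanal | C[C@H](C=O)[C@@H]1CC[C@](C)(C=C)OO1 | intermediate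
19 | (2S)-2-[(3S,6R)-6-ethenyl-6-methyl-1,2-dioxan-3-yl]propanoic acid | C[C@H](C(=O)O)[C@@H]1CC[C@](C)(C=C)OO1 | intermediate
20 | 2,2-dimethylcyclohexan-1-one | CC1(C)CCCCC1=O | starting material
21 | dimethyl carbonate | COC(=O)OC | starting material
22 | methyl 3,3-dimethyl-2-oxocyclohexane-1-carboxylate (racemic) | COC(=O)C1CCCC(C)(C)C1=O | intermediate
23 | methyl 3,3-dimethyl-2-{[(trifluoromethyl)sulfonyl]oxy}cyclohex-1-ene-1-carboxylate | COC(=O)C1=C(OS(=O)(=O)C(F)(F)F)C(C)(C)CCC1 | intermediate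
24 | (4-iodobut-1-yn-1-yl)trimethylsilane | C[Si](C)(C)C#CCCI | starting material
25 | iodo[4-(trimethylsilyl)but-3-yn-1-yl]zinc | C[Si](C)(C)C#CCC[Zn]I | intermediate
26 | methyl 3,3-dimethyl-2-[4-(trimethylsilyl)but-3-yn-1-yl]cyclohex-1-ene-1-carboxylate | COC(=O)C1=C(CCC#C[Si](C)(C)C)C(C)(C)CCC1 | intermediate
27 | {3,3-dimethyl-2-[4-(trimethylsilyl)but-3-yn-1-yl]cyclohex-1-en-1-yl}methanol | OCC1=C(CCC#C[Si](C)(C)C)C(C)(C)CCC1 | intermediate
28 | [2-(but-3-yn-1-yl)-3,3-dimethylcyclohex-1-en-1-yl]methanol | OCC1=C(CCC#C)C(C)(C)CCC1 | intermediate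
29 | [2-(but-3-yn-1-yl)-3,3-dimethylcyclohex-1-en-1-yl]methyl diethyl phosphate | CCOP(=O)(OCC)OCC1=C(CCC#C)C(C)(C)CCC1 | intermediate
30 | [(1Z)-4-(2-{[(diethoxyphosphoryl)oxy]methyl}-6,6-dimethylcyclohex-1-en-1-yl)-1-(4,4,5,5-tetramethyl-1,3,2-dioxaborolan-2-yl)but-1-en-2-yl]copper (Xantphos-ligated) | CCOP(=O)(OCC)OCC1=C(CC/C([Cu])=C/B2OC(C)(C)C(C)(C)O2)C(C)(C)CCC1 | intermediate
31 | 2-{(Z)-[5,5-dimethyl-3,4,5,6,7,8-hexahydronaphthalen-2(1H)-ylidene]methyl}-4,4,5,5-tetramethyl-1,3,2-dioxaborolane | CC1(C)OB(OC1(C)C)/C=C2/CCC3=C(CCCC3(C)C)C2 | intermediate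
32 | (2Z)-2-(iodomethylidene)-5,5-dimethyl-1,2,3,4,5,6,7,8-octahydronaphthalene | I/C=C1/CCC2=C(CCCC2(C)C)C1 | intermediate
33 | 9-borabicyclo[3.3.1]nonan-9-yl (2S)-2-[(3S,6S)-6-[2-(9-borabicyclo[3.3.1]nonan-9-yl)ethyl]-6-methyl-1,2-dioxan-3-yl]propanoate | C[C@H](C(=O)OB3C4CCCC3CCC4)[C@@H]1CC[C@](C)(CCB5C6CCCC5CCC6)OO1 | intermediate
34 | (2S)-2-[(3S,6S)-6-{3-[(2Z)-5,5-dimethyl-3,4,5,6,7,8-hexahydronaphthalen-2(1H)-ylidene]propyl}-6-methyl-1,2-dioxan-3-yl]propanoic acid | C[C@H](C(=O)O)[C@@H]1CC[C@](C)(CC/C=C2/CCC3=C(CCCC3(C)C)C2)OO1 | target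

**Step count and risks**
Total steps: 21. Longest linear sequence: 13 (steps 1–12, then 21); the octalin branch is 8 steps (13–20) before the union.

The three steps most likely to fail:

Step 19 (new ring closure; protodecupration, copper acetylide formation or direct attack of the copper boryl on the phosphate could compete). The fallback sets out from 28 and comes back at 32. It fixes the alkene geometry by a palladium-catalysed syn-distannation and closes ring A by an intramolecular Stille coupling. Me3SnSnMe3 and Pd(PPh3)4 (THF, 60 °C) add both tin groups to the same face of the alkyne of 28 and give {2-[(3Z)-3,4-bis(trimethylstannyl)but-3-en-1-yl]-3,3-dimethylcyclohex-1-en-1-yl}methanol F1. MsCl, LiCl and 2,4,6-collidine in DMF at 0 °C give the allylic chloride 1-(chloromethyl)-2-[(3Z)-3,4-bis(trimethylstannyl)but-3-en-1-yl]-3,3-dimethylcyclohex-1-ene F2. Pd2(dba)3 with AsPh3 in NMP at 50 °C couples the allylic chloride with the internal stannane only, because coupling at the terminal tin would need a trans-cycloheptene. This gives {(Z)-[5,5-dimethyl-3,4,5,6,7,8-hexahydronaphthalen-2(1H)-ylidene]methyl}trimethylstannane F3 with tin cis to C1, and I2 in CH2Cl2 at 0 °C converts it into 32 with retention.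

Step 21 (a free carboxylic acid and a peroxide oxygen three atoms from boron during hydroboration and palladium catalysis). The fallback sets out from 16 and 32 and comes back at 34. The union is made on the silyl ether and the acid is unveiled afterwards. 16 is hydroborated with 9-BBN-H (1.2 equiv, THF) to 9-{2-[(3S,6S)-6-{(2R)-1-[(tert-butyldiphenylsilyl)oxy]propan-2-yl}-3-methyl-1,2-dioxan-3-yl]ethyl}-9-borabicyclo[3.3.1]nonane F4, which is not isolated. It is coupled with 32 (PdCl2(dppf), AsPh3, Cs2CO3, DMF/H2O, 20 °C) to tert-butyl{(2R)-2-[(3S,6S)-6-{3-[(2Z)-5,5-dimethyl-3,4,5,6,7,8-hexahydronaphthalen-2(1H)-ylidene]propyl}-6-methyl-1,2-dioxan-3-yl]propoxy}diphenylsilane F5. Bu4NF/AcOH gives (2R)-2-[(3S,6S)-6-{3-[(2Z)-5,5-dimethyl-3,4,5,6,7,8-hexahydronaphthalen-2(1H)-ylidene]propyl}-6-methyl-1,2-dioxan-3-yl]propan-1-ol F6. Dess–Martin periodinane with NaHCO3 gives (2S)-2-[(3S,6S)-6-{3-[(2Z)-5,5-dimethyl-3,4,5,6,7,8-hexahydronaphthalen-2(1H)-ylidene]propyl}-6-methyl-1,2-dioxan-3-yl]propanal F7. NaClO2/NaH2PO4 with a large excess of 2-methylbut-2-ene in t-BuOH/H2O then gives 34.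

Step 9 (SN2 at a β-branched secondary mesylate competes with E2, and the β-hydroxy hydroperoxide can fragment under base). The fallback sets out from 11 and comes back at 14. The order of the two C–O bond formations is reversed, so the ring closes by an acid-catalysed epoxide opening. Ozonolysis of 2,3-dimethylbut-2-ene in MeOH/CH2Cl2 at −78 °C gives 2-hydroperoxy-2-methoxypropane F8. Its caesium salt (CsOH·H2O, DMF, 0 °C) displaces the mesylate of 11 with inversion and gives tert-butyl({(2R,3S,6E)-3-[(2-methoxypropan-2-yl)peroxy]-2,6-dimethyloct-6-en-1-yl}oxy)diphenylsilane F9. The Shi epoxidation of step 7 then gives tert-butyl({(2R,3S)-5-[(2S,3S)-2,3-dimethyloxiran-2-yl]-3-[(2-methoxypropan-2-yl)peroxy]-2-methylpentyl}oxy)diphenylsilane F10. Aqueous AcOH in THF removes the ketal to give tert-butyl({(2R,3S)-5-[(2S,3S)-2,3-dimethyloxiran-2-yl]-3-hydroperoxy-2-methylpentyl}oxy)diphenylsilane F11, which is not isolated. Camphorsulfonic acid (5 mol%, CH2Cl2, 0 °C) makes it open the epoxide at the tertiary carbon (6-exo, inversion) to give 14.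

Further compounds
F1 | step 19 | {2-[(3Z)-3,4-bis(trimethylstannyl)but-3-en-1-yl]-3,3-dimethylcyclohex-1-en-1-yl}methanol | OCC1=C(CC/C(=C/[Sn](C)(C)C)[Sn](C)(C)C)C(C)(C)CCC1
F2 | step 19 | 1-(chloromethyl)-2-[(3Z)-3,4-bis(trimethylstannyl)but-3-en-1-yl]-3,3-dimethylcyclohex-1-ene | ClCC1=C(CC/C(=C/[Sn](C)(C)C)[Sn](C)(C)C)C(C)(C)CCC1
F3 | step 19 | {(Z)-[5,5-dimethyl-3,4,5,6,7,8-hexahydronaphthalen-2(1H)-ylidene]methyl}trimethylstannane | C[Sn](C)(C)/C=C1/CCC2=C(CCCC2(C)C)C1
F4 | step 21 | 9-{2-[(3S,6S)-6-{(2R)-1-[(tert-butyldiphenylsilyl)oxy]propan-2-yl}-3-methyl-1,2-dioxan-3-yl]ethyl}-9-borabicyclo[3.3.1]nonane | C[C@H](CO[Si](c2ccccc2)(c3ccccc3)C(C)(C)C)[C@@H]1CC[C@](C)(CCB4C5CCCC4CCC5)OO1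
F5 | step 21 | tert-butyl{(2R)-2-[(3S,6S)-6-{3-[(2Z)-5,5-dimethyl-3,4,5,6,7,8-hexahydronaphthalen-2(1H)-ylidene]propyl}-6-methyl-1,2-dioxan-3-yl]propoxy}diphenylsilane | C[C@H](CO[Si](c2ccccc2)(c3ccccc3)C(C)(C)C)[C@@H]1CC[C@](C)(CC/C=C4/CCC5=C(CCCC5(C)C)C4)OO1
F6 | step 21 | (2R)-2-[(3S,6S)-6-{3-[(2Z)-5,5-dimethyl-3,4,5,6,7,8-hexahydronaphthalen-2(1H)-ylidene]propyl}-6-methyl-1,2-dioxan-3-yl]propan-1-ol | C[C@H](CO)[C@@H]1CC[C@](C)(CC/C=C2/CCC3=C(CCCC3(C)C)C2)OO1
F7 | step 21 | (2S)-2-[(3S,6S)-6-{3-[(2Z)-5,5-dimethyl-3,4,5,6,7,8-hexahydronaphthalen-2(1H)-ylidene]propyl}-6-methyl-1,2-dioxan-3-yl]propanal | C[C@H](C=O)[C@@H]1CC[C@](C)(CC/C=C2/CCC3=C(CCCC3(C)C)C2)OO1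
F8 | step 9 | 2-hydroperoxy-2-methoxypropane | COC(C)(C)OO
F9 | step 9 | tert-butyl({(2R,3S,6E)-3-[(2-methoxypropan-2-yl)peroxy]-2,6-dimethyloct-6-en-1-yl}oxy)diphenylsilane | C[C@H](CO[Si](c1ccccc1)(c2ccccc2)C(C)(C)C)[C@@H](OOC(C)(C)OC)CC/C(C)=C/C
F10 | step 9 | tert-butyl({(2R,3S)-5-[(2S,3S)-2,3-dimethyloxiran-2-yl]-3-[(2-methoxypropan-2-yl)peroxy]-2-methylpentyl}oxy)diphenylsilane | C[C@H](CO[Si](c2ccccc2)(c3ccccc3)C(C)(C)C)[C@@H](OOC(C)(C)OC)CC[C@@]1(C)[C@H](C)O1
F11 | step 9 | tert-butyl({(2R,3S)-5-[(2S,3S)-2,3-dimethyloxiran-2-yl]-3-hydroperoxy-2-methylpentyl}oxy)diphenylsilane | C[C@H](CO[Si](c2ccccc2)(c3ccccc3)C(C)(C)C)[C@@H](OO)CC[C@@]1(C)[C@H](C)O1
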